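**Strategy**

The route rests on cutting ring A (O, C7, C8, C9, C10) at its O–C7 bond together with the C5–C6 bond. A divalent-palladium-catalysed anti-oxypalladation of the terminal alkyne C6≡C7 by the C10 hydroxyl, with capture of the vinylpalladium by allyl chloride, should close ring A, forge C5–C6 and fix the 6E enol ether in one operation. It exploits the exocyclic C6=C7 enol ether and the cis disposition of O10 and the C9 side chain on ring B. The precursor is a monocyclic ring B diol bearing a propargylic C8 alcohol and the C13 bromide; the Z-enyne and the C8 bromide are added afterwards.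

Key step: step 7

Numbering used throughout: C1≡C2–C3=C4–C5–C6=C7–C8–C9–C10–C11–C12–C13–C14–C15; ring A = O, C7, C8, C9, C10; ring B = O, C9, C10, C11, C12. The target is 8S,9R,10S,12R,13S, 3Z, 6E.

Remark on the chemistry: in step 2 the (S)-configured diarylprolinol silyl ether is assumed to deliver (S)-2-bromobutanal; if the facial sense is the opposite, its antipode is used.

**Route**

Step 1
Reactants: 1 3-(trimethylsilyl)prop-2-ynal; 2 1-(triphenylphosphoranylidene)propan-2-one
Product: 3 (E)-6-(trimethylsilyl)hex-3-en-5-yn-2-one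
Conditions: CH2Cl2, rt
Reagents that add atoms: none
Why: Wittig olefination with a stabilised acyl ylide should give the E enone selectively.

Step 2
Reactants: 4 butanal
Product: 5 (S)-2-bromobutanal
Conditions: (S)-α,α-diphenylprolinol trimethylsilyl ether (5 mol %), N-bromosuccinimide (slow addition), (CF3)2CHOH, trace H2O, 0 °C; cold solution used at once
Reagents that add atoms: N-bromosuccinimide, O=C1CCC(=O)N1Br
Why: Enamine-catalysed asymmetric α-bromination, in which the diarylprolinol silyl ether shields one enamine face and sets C13.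

Step 3
Reactants: 3 (E)-6-(trimethylsilyl)hex-3-en-5-yn-2-one; 5 (S)-2-bromobutanal
Product: 7 (3E,7R,8S)-8-bromo-7-hydroxy-1-(trimethylsilyl)dec-3-en-1-yn-5-one, via lithium enolate 6 (not isolated)
Conditions: LiN(i-Pr)2, THF, −78 °C; then 5, −78 °C; AcOH quench at −78 °C
Reagents that add atoms: none
Why: Lithium aldol addition to an α-haloaldehyde through the Cornforth (polar Felkin–Anh) transition state should give the 1,2-anti bromohydrin, so that C13 sets C12 as R.

Step 4
Reactants: 7 (3E,7R,8S)-8-bromo-7-hydroxy-1-(trimethylsilyl)dec-3-en-1-yn-5-one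
Product: 9 (3S,4R,6S,7E)-3-bromo-10-(trimethylsilyl)dec-7-en-9-yne-4,6-diol, via diethylboryl chelate 8 (not isolated)
Conditions: Et2BOMe, THF/MeOH, −78 °C; then NaBH4, −78 °C; MeOH work-up
Reagents that add atoms: none
Why: Narasaka–Prasad reduction, in which external hydride attacks the six-membered boron chelate to give the 1,3-syn diol, so that C12 sets C10 as S.

Step 5
Reactants: 9 (3S,4R,6S,7E)-3-bromo-10-(trimethylsilyl)dec-7-en-9-yne-4,6-diol
Product: 11 (2R,3S,5R)-5-[(1S)-1-bromopropyl]-2-[(1S)-1-hydroxy-3-(trimethylsilyl)prop-2-yn-1-yl]oxolan-3-ol, via epoxy alcohol 10 (not isolated)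
Conditions: Ti(OiPr)4, L-(+)-diisopropyl tartrate, t-BuOOH, 4 Å molecular sieves, CH2Cl2, −20 °C; then camphorsulfonic acid (cat.), CH2Cl2, 0 °C on the crude epoxide
Reagents that add atoms: tert-butyl hydroperoxide, CC(C)(C)OO
Why: Sharpless asymmetric epoxidation in the matched sense (the 10S carbinol is the fast-reacting enantiomer with the L-tartrate and gives the erythro trans-epoxide) sets C8 and C9, and 5-exo-tet opening by the C12 hydroxyl with inversion at C9 then closes ring B.

Step 6
Reactants: 11 (2R,3S,5R)-5-[(1S)-1-bromopropyl]-2-[(1S)-1-hydroxy-3-(trimethylsilyl)prop-2-yn-1-yl]oxolan-3-ol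
Product: 12 (2R,3S,5R)-5-[(1S)-1-bromopropyl]-2-[(1S)-1-hydroxyprop-2-yn-1-yl]oxolan-3-ol
Conditions: K2CO3 (cat.), MeOH, 0 °C
Reagents that add atoms: none
Why: Base-catalysed protiodesilylation of the alkynylsilane should free the terminal alkyne without touching the secondary bromide.

Step 7
Reactants: 12 (2R,3S,5R)-5-[(1S)-1-bromopropyl]-2-[(1S)-1-hydroxyprop-2-yn-1-yl]oxolan-3-ol; 13 allyl chloride
Product: 15 (4E,6R,7S,8S,10R,11S)-11-bromo-5,8:7,10-diepoxytrideca-1,4-dien-6-ol, via vinylpalladium chloride 14 (not isolated)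
Conditions: PdCl2(MeCN)2 (5 mol %), methyloxirane (5 equiv), THF, 0 °C to rt; 13 in tenfold excess
Reagents that add atoms: none
Why: PdCl2(MeCN)2 π-activates the terminal alkyne and the C10 hydroxyl adds to C7 from the face opposite the metal (anti-oxypalladation), giving the σ-vinylpalladium 14 with palladium on C6 trans to oxygen; carbopalladation of allyl chloride at its CH2 terminus and β-chloride elimination then form C5–C6 with retention and return divalent palladium. The closest known reaction type is the oxypalladation–allylation of alkynols and alkynoates with allyl halides. Ring A closes in the 5-exo-dig mode and must be cis-fused because O10 and the C9 side chain are cis on ring B. No new stereocentre arises; the 6E geometry is controlled by the anti addition followed by stereoretentive C–C bond formation. The step needs 5-exo over 6-endo closure, which the terminal alkyne and the 1,3-relation of O10 to C7 secure, and allyl capture over protodepalladation, which excess allyl chloride and methyloxirane as HCl scavenger secure. The C8 hydroxyl cannot compete because it would have to form a three- or four-membered ring.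

Step 8
Reactants: 16 bromoethene; 17 ethynyltri(propan-2-yl)silane
Product: 18 (but-3-en-1-yn-1-yl)tri(propan-2-yl)silane
Conditions: Pd(PPh3)2Cl2 (2 mol %), CuI (4 mol %), i-Pr2NH, THF, 0 °C to rt
Reagents that add atoms: none
Why: Sonogashira coupling of a vinyl bromide with a terminal alkyne should give the conjugated enyne.

Step 9
Reactants: 15 (4E,6R,7S,8S,10R,11S)-11-bromo-5,8:7,10-diepoxytrideca-1,4-dien-6-ol; 18 (but-3-en-1-yn-1-yl)tri(propan-2-yl)silane
Product: 19 (3Z,6E,8R,9S,10S,12R,13S)-13-bromo-7,10:9,12-diepoxy-1-(triisopropylsilyl)pentadeca-3,6-dien-1-yn-8-ol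
Conditions: second-generation Grubbs catalyst (10 mol %), 18 (4 equiv), CH2Cl2, 40 °C
Reagents that add atoms: none
Why: Cross-metathesis of a terminal alkene with a conjugated enyne is kinetically Z-selective, and the trisubstituted enol ether and the free hydroxyl should not take part.

Step 10
Reactants: 19 (3Z,6E,8R,9S,10S,12R,13S)-13-bromo-7,10:9,12-diepoxy-1-(triisopropylsilyl)pentadeca-3,6-dien-1-yn-8-ol
Product: 20 (3Z,6E,8R,9S,10S,12R,13S)-13-bromo-7,10:9,12-diepoxypentadeca-3,6-dien-1-yn-8-ol
Conditions: Bu4NF, THF, 0 °C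
Reagents that add atoms: none
Why: Fluoride-mediated cleavage of the alkynyl C–Si bond should free the terminal enyne while the C8 position is still an alcohol.

Step 11
Reactants: 20 (3Z,6E,8R,9S,10S,12R,13S)-13-bromo-7,10:9,12-diepoxypentadeca-3,6-dien-1-yn-8-ol
Product: 21 (3Z,6E,8S,9R,10S,12R,13S)-8,13-dibromo-7,10:9,12-diepoxypentadeca-3,6-dien-1-yne
Conditions: CBr4, PPh3, 2,6-lutidine, CH2Cl2, −20 to 0 °C
Reagents that add atoms: tetrabromomethane, BrC(Br)(Br)Br
Why: Appel bromination, in which bromide displaces the activated C8 oxygen by SN2 from the convex face, should invert C8 to S under buffered conditions that spare the enol ether.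

**Compound list**

1 | 3-(trimethylsilyl)prop-2-ynal | C[Si](C)(C)C#CC=O | starting material
2 | 1-(triphenylphosphoranylidene)propan-2-one | CC(=O)C=P(c1ccccc1)(c1ccccc1)c1ccccc1 | starting material
3 | (E)-6-(trimethylsilyl)hex-3-en-5-yn-2-one | CC(=O)/C=C/C#C[Si](C)(C)C | intermediate
4 | butanal | CCCC=O | starting material
5 | (S)-2-bromobutanal | CC[C@H](Br)C=O | intermediate
6 | lithium enolate of 3 (not isolated) | [Li]OC(=C)/C=C/C#C[Si](C)(C)C | intermediate
7 | (3E,7R,8S)-8-bromo-7-hydroxy-1-(trimethylsilyl)dec-3-en-1-yn-5-one | C[Si](C)(C)C#C/C=C/C(=O)C[C@@H](O)[C@@H](Br)CC | intermediate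
8 | O-diethylboryl chelate of 7 (not isolated) | CCB(CC)O[C@H](CC(=O)/C=C/C#C[Si](C)(C)C)[C@@H](Br)CC | intermediate
9 | (3S,4R,6S,7E)-3-bromo-10-(trimethylsilyl)dec-7-en-9-yne-4,6-diol | C[Si](C)(C)C#C/C=C/[C@@H](O)C[C@@H](O)[C@@H](Br)CC | intermediate
10 | (1S,3R,4S)-4-bromo-1-[(2S,3S)-3-(trimethylsilylethynyl)oxiran-2-yl]hexane-1,3-diol (not isolated) | C[Si](C)(C)C#C[C@@H]1O[C@H]1[C@@H](O)C[C@@H](O)[C@@H](Br)CC | intermediate
11 | (2R,3S,5R)-5-[(1S)-1-bromopropyl]-2-[(1S)-1-hydroxy-3-(trimethylsilyl)prop-2-yn-1-yl]oxolan-3-ol | C[Si](C)(C)C#C[C@H](O)[C@@H]1O[C@H](C[C@@H]1O)[C@@H](Br)CC | intermediate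
12 | (2R,3S,5R)-5-[(1S)-1-bromopropyl]-2-[(1S)-1-hydroxyprop-2-yn-1-yl]oxolan-3-ol | C#C[C@H](O)[C@@H]1O[C@H](C[C@@H]1O)[C@@H](Br)CC | intermediate
13 | allyl chloride (3-chloroprop-1-ene) | C=CCCl | starting material
14 | (E)-σ-vinylpalladium chloride from 5-exo-dig oxypalladation of 12, Pd on C6 trans to the ring oxygen (not isolated) | Cl[Pd]/C=C1/O[C@H]2C[C@H]([C@@H](Br)CC)O[C@H]2[C@H]1O | intermediate
15 | (4E,6R,7S,8S,10R,11S)-11-bromo-5,8:7,10-diepoxytrideca-1,4-dien-6-ol | C=CC/C=C1/O[C@H]2C[C@H]([C@@H](Br)CC)O[C@H]2[C@H]1O | intermediate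
16 | bromoethene (vinyl bromide) | BrC=C | starting material
17 | ethynyltri(propan-2-yl)silane | C#C[Si](C(C)C)(C(C)C)C(C)C | starting material
18 | (but-3-en-1-yn-1-yl)tri(propan-2-yl)silane | C=CC#C[Si](C(C)C)(C(C)C)C(C)C | intermediate
19 | (3Z,6E,8R,9S,10S,12R,13S)-13-bromo-7,10:9,12-diepoxy-1-(triisopropylsilyl)pentadeca-3,6-dien-1-yn-8-ol | CC(C)[Si](C(C)C)(C(C)C)C#C/C=C\C/C=C1/O[C@H]2C[C@H]([C@@H](Br)CC)O[C@H]2[C@H]1O | intermediate
20 | (3Z,6E,8R,9S,10S,12R,13S)-13-bromo-7,10:9,12-diepoxypentadeca-3,6-dien-1-yn-8-ol | C#C/C=C\C/C=C1/O[C@H]2C[C@H]([C@@H](Br)CC)O[C@H]2[C@H]1O | intermediate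
21 | (3Z,6E,8S,9R,10S,12R,13S)-8,13-dibromo-7,10:9,12-diepoxypentadeca-3,6-dien-1-yne | C#C/C=C\C/C=C1/O[C@H]2C[C@H]([C@@H](Br)CC)O[C@H]2[C@@H]1Br | target

**Count and risks**

Total steps: 11. Longest linear sequence: 9 steps (steps 1, 3, 4, 5, 6, 7, 9, 10, 11).

Steps most likely to fail:

1. Step 11. Activation of the allylic C8 alcohol next to the enol ether may lead to allylic transposition or ionisation with loss of configuration at C8, or to acid-induced migration of the exocyclic double bond. The fallback sets out from 12 and comes back at 21, placing the bromide at the propargylic stage where SN2 is clean. Diol 12 would be converted with SO2Cl2 and Et3N (CH2Cl2, −78 °C) into the six-membered C8,C10-cyclic sulfate F1. LiBr in THF should open it at the propargylic C8 with inversion to the lithium C10-sulfate of the propargylic bromide F2, which is hydrolysed in the same flask (cat. H2SO4, one equivalent of H2O) to the bromo alcohol F3. The same divalent-palladium cyclisation–allylation with 13 would give the allylated bicyclic dibromide F4, enyne cross-metathesis with 18 the silylated enyne dibromide F5, and Bu4NF buffered with AcOH would give 21.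

2. Step 9. The cross-metathesis may show poor Z-selectivity, and ruthenium hydride may move the terminal alkene into conjugation with the enol ether. The fallback sets out from 12 and comes back at 19, building the Z-alkene from a geometrically pure C3 unit and closing ring A by syn addition. Copper-mediated coupling of the terminal alkyne of 12 with (Z)-1,3-dichloropropene (CuI, K2CO3, DMF) would give the skipped (Z)-chloroenyne diol F6. La[N(SiMe3)2]3-catalysed hydroalkoxylation (syn insertion of the internal alkyne into the La–O bond, then protonolysis) should close ring A to the bicyclic 6E enol ether (Z)-vinyl chloride F7. Sonogashira coupling of F7 with 17 (PdCl2(PhCN)2, CuI, piperidine) would then give 19 with retention of the Z geometry.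

3. Step 7. Protodepalladation of the vinylpalladium may outrun allyl capture, or the catalyst may be reduced to inactive palladium black. The fallback sets out from 12 and comes back at 15, separating ring closure from C–C bond formation. Iodocyclisation with N-iodosuccinimide (NaHCO3, MeCN, 0 °C) should give by anti addition the (E)-iodomethylene bicyclic alcohol F8. Stille coupling of F8 with allyltributylstannane (Pd(PPh3)4, CuI, DMF; zerovalent palladium) would give 15 with retention.

Further compounds
F1 | step 11 | C8,C10-cyclic sulfate of 12 | C#C[C@@H]1OS(=O)(=O)O[C@H]2C[C@H]([C@@H](Br)CC)O[C@@H]12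
F2 | step 11 | lithium (2R,3S,5R)-2-[(1R)-1-bromoprop-2-yn-1-yl]-5-[(1S)-1-bromopropyl]oxolan-3-yl sulfate | C#C[C@@H](Br)[C@@H]1O[C@H](C[C@@H]1OS(=O)(=O)[O-])[C@@H](Br)CC.[Li+]
F3 | step 11 | (2R,3S,5R)-2-[(1R)-1-bromoprop-2-yn-1-yl]-5-[(1S)-1-bromopropyl]oxolan-3-ol | C#C[C@@H](Br)[C@@H]1O[C@H](C[C@@H]1O)[C@@H](Br)CC
F4 | step 11 | allylated bicyclic dibromide (C8 bromide analogue of 15) | C=CC/C=C1/O[C@H]2C[C@H]([C@@H](Br)CC)O[C@H]2[C@@H]1Br
F5 | step 11 | 1-(triisopropylsilyl) derivative of 21 | CC(C)[Si](C(C)C)(C(C)C)C#C/C=C\C/C=C1/O[C@H]2C[C@H]([C@@H](Br)CC)O[C@H]2[C@@H]1Br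
F6 | step 9 | (2R,3S,5R)-5-[(1S)-1-bromopropyl]-2-[(1S,5Z)-6-chloro-1-hydroxyhex-5-en-2-yn-1-yl]oxolan-3-ol | Cl/C=C\CC#C[C@H](O)[C@@H]1O[C@H](C[C@@H]1O)[C@@H](Br)CC
F7 | step 9 | bicyclic 6E enol ether carrying the (Z)-3-chloroallyl group (C3 chloride analogue of 20) | Cl/C=C\C/C=C1/O[C@H]2C[C@H]([C@@H](Br)CC)O[C@H]2[C@H]1O
F8 | step 7 | (E)-iodomethylene bicyclic alcohol (C6 iodide analogue of 15) | I/C=C1/O[C@H]2C[C@H]([C@@H](Br)CC)O[C@H]2[C@H]1O
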